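## Retrosynthetic overview

1. Enabling feature (indene numbering of the target): the cyclohexene ring C3a–C4–C5–C6=C7–C7a has its only double bond, C6=C7, opposite the ring-fusion bond C3a–C7a and the bond C4–C5 between the two quaternary carbons, and C4 carries the carboxyl carbon. This is a Diels–Alder retron, and the cyclopentene double bond C2=C3 is a ready-made cis three-atom tether.
2. Key disconnection: C3a–C7a and C4–C5 together, by a biomimetic intramolecular Diels–Alder reaction of the open-chain (2E,4Z,6S,7E,9E,11E,13E)-hexaenal (formyl in place of CO2H). Cyclopentene and cyclohexene close in the same step, no ring exists before it, and four of the five stereocentres follow from the single C6 stereocentre.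
3. Hexaenal ⇐ hexaenoate ⇐ Negishi union at C8–C9 of a (1E,3E,5E)-iodotriene (from propargyl alcohol and diethyl cinnamylphosphonate) with an (E)-iodoalkene that carries the (2E,4Z)-dienoate.
4. Dienoate ⇐ Still–Gennari (C4=C5, Z) and Wittig (C2=C3, E) olefinations; iodoalkene ⇐ hydrozirconation–iodination of a methyl alkyne; stereocentre ⇐ (R)-Roche ester.
5. After the cycloaddition only the oxidation CHO → CO2H remains.

Key step: step 18

Remark: chain atoms are numbered C1–C14 from the carbonyl carbon to the phenyl-bearing carbon; conjugate bases made by simple deprotonation (acetylide, phosphonate carbanions) are counted with their parent compounds, while organometallic intermediates from hydrometalation, carbometalation, halogen–metal exchange or transmetalation are numbered.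

## Route

Step 1
Reactants: 1 methyl (R)-3-hydroxy-2-methylpropanoate
Product: 2 methyl (R)-3-[(tert-butyldimethylsilyl)oxy]-2-methylpropanoate
Conditions: TBSCl, imidazole, CH2Cl2, 0 °C → rt
Reagents that add atoms: tert-butyldimethylsilyl chloride CC(C)(C)[Si](C)(C)Cl
Why: Imidazole-promoted silylation of the primary alcohol (silyl ether protection) should proceed without touching the ester or the α-stereocentre, which comes from the chiral pool.

Step 2
Reactants: 2 methyl (R)-3-[(tert-butyldimethylsilyl)oxy]-2-methylpropanoate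
Product: 3 (R)-3-[(tert-butyldimethylsilyl)oxy]-2-methylpropanal
Conditions: i-Bu2AlH (1.1 equiv), CH2Cl2, −78 °C; MeOH, then aq. KNaC4H4O6
Reagents that add atoms: none
Why: Partial ester reduction with i-Bu2AlH at −78 °C stops at the aluminium hemiacetal, which releases the aldehyde only on work-up, and the cold non-basic conditions should leave the α-stereocentre intact.

Step 3
Reactants: 3 (R)-3-[(tert-butyldimethylsilyl)oxy]-2-methylpropanal
Product: 4 (S)-tert-butyldimethyl[(2-methylbut-3-yn-1-yl)oxy]silane
Conditions: dimethyl (1-diazo-2-oxopropyl)phosphonate, K2CO3, MeOH, 0 °C → rt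
Reagents that add atoms: dimethyl (1-diazo-2-oxopropyl)phosphonate CC(=O)C(=[N+]=[N-])P(=O)(OC)OC
Why: Seyferth–Gilbert homologation in the Ohira–Bestmann variant converts the aldehyde into the terminal alkyne under K2CO3/MeOH conditions mild enough for this β-silyloxy α-methyl aldehyde, so the stereocentre should be retained.

Step 4
Reactants: 4 (S)-tert-butyldimethyl[(2-methylbut-3-yn-1-yl)oxy]silane
Product: 5 (S)-tert-butyldimethyl[(2-methylpent-3-yn-1-yl)oxy]silane
Conditions: n-BuLi, THF, −78 °C; MeI, −78 °C → rt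
Reagents that add atoms: iodomethane CI
Why: Deprotonation of the terminal alkyne and SN2 methylation of the lithium acetylide should give the methyl alkyne, the propargylic C–H not being acidic enough to be touched at −78 °C.

Step 5
Reactants: 5 (S)-tert-butyldimethyl[(2-methylpent-3-yn-1-yl)oxy]silane
Product: 7 (S,E)-tert-butyl[(4-iodo-2-methylpent-3-en-1-yl)oxy]dimethylsilane, via alkenylzirconocene chloride 6 (not isolated)
Conditions: Cp2Zr(H)Cl (2 equiv), THF, 50 °C; then I2, 0 °C
Reagents that add atoms: iodine II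
Why: Hydrozirconation (Schwartz reagent) is a syn addition, excess reagent at 50 °C should equilibrate zirconium to the less hindered methyl-bearing alkyne carbon, and iodinolysis with retention should give the (E)-2-iodoalkene.

Step 6
Reactants: 7 (S,E)-tert-butyl[(4-iodo-2-methylpent-3-en-1-yl)oxy]dimethylsilane
Product: 8 (S,E)-4-iodo-2-methylpent-3-en-1-ol
Conditions: CSA (10 mol%), MeOH/CH2Cl2, 0 °C → rt
Reagents that add atoms: none
Why: Acid-catalysed methanolysis of the primary silyl ether (desilylation) should leave the vinyl iodide and the allylic stereocentre untouched.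

Step 7
Reactants: 8 (S,E)-4-iodo-2-methylpent-3-en-1-ol
Product: 9 (S,E)-4-iodo-2-methylpent-3-enal
Conditions: Dess–Martin periodinane, NaHCO3, CH2Cl2, 0 °C → rt; used directly
Reagents that add atoms: none
Why: Buffered Dess–Martin oxidation is fast and non-basic, and enolisation towards the conjugated dienol is disfavoured by allylic 1,3-strain with the cis methyl group of the iodoalkene, so the aldehyde should form without epimerisation.

Step 8
Reactants: 10 methyl 2-[bis(2,2,2-trifluoroethoxy)phosphoryl]acetate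
Product: 11 methyl 2-[bis(2,2,2-trifluoroethoxy)phosphoryl]butanoate (racemic)
Conditions: NaH (1.0 equiv), DMF, 0 °C; EtI, 0 °C → rt
Reagents that add atoms: iodoethane CCI
Why: C-Alkylation (SN2) of the sodium salt of the doubly stabilised phosphonoacetate with iodoethane should give the α-ethyl Still–Gennari reagent, whose α-stereocentre is irrelevant because it becomes sp2 in the next step.

Step 9
Reactants: 9 (S,E)-4-iodo-2-methylpent-3-enal; 11 methyl 2-[bis(2,2,2-trifluoroethoxy)phosphoryl]butanoate
Product: 12 methyl (2Z,4R,5E)-2-ethyl-6-iodo-4-methylhepta-2,5-dienoate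
Conditions: 11, KN(SiMe3)2, 18-crown-6, THF, −78 °C; then 9, −78 °C
Reagents that add atoms: none
Why: Still–Gennari olefination: the electron-poor bis(trifluoroethyl) phosphonate under dissociating KN(SiMe3)2/18-crown-6 conditions eliminates rapidly from the kinetic adduct and should deliver the (Z)-trisubstituted enoate, while addition at −78 °C should outpace enolisation of the α-stereocentre.

Step 10
Reactants: 12 methyl (2Z,4R,5E)-2-ethyl-6-iodo-4-methylhepta-2,5-dienoate
Product: 13 (2Z,4R,5E)-2-ethyl-6-iodo-4-methylhepta-2,5-dien-1-ol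
Conditions: i-Bu2AlH (2.5 equiv), CH2Cl2, −78 °C; aq. KNaC4H4O6
Reagents that add atoms: none
Why: 1,2-Reduction of the enoate with excess i-Bu2AlH should give the (Z)-allylic alcohol with the vinyl iodide and both alkene geometries unchanged.

Step 11
Reactants: 13 (2Z,4R,5E)-2-ethyl-6-iodo-4-methylhepta-2,5-dien-1-ol; 14 ethyl 2-(triphenylphosphoranylidene)propanoate
Product: 16 ethyl (2E,4Z,6R,7E)-4-ethyl-8-iodo-2,6-dimethylnona-2,4,7-trienoate, via iododienal 15 (not isolated)
Conditions: MnO2 (excess), 14, CH2Cl2, rt → 40 °C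
Reagents that add atoms: none
Why: Tandem allylic oxidation–Wittig olefination: MnO2 oxidises only the allylic alcohol and the stabilised ylide traps the (Z)-enal as it forms, which should limit Z-to-E isomerisation and give the new trisubstituted alkene with E geometry.

Step 12
Reactants: 17 prop-2-yn-1-ol
Product: 19 (E)-3-iodo-2-methylprop-2-en-1-ol, via alkenylalane 18 (not isolated)
Conditions: Me3Al (2.5 equiv), Cp2ZrCl2 (0.25 equiv), CH2Cl2, 0 °C → rt; then I2, THF, −30 → 0 °C; aq. K2CO3
Reagents that add atoms: trimethylaluminium C[Al](C)C; iodine II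
Why: Zirconium-catalysed carboalumination (Negishi) adds methyl and aluminium syn across the alkyne with methyl at the internal carbon, and iodinolysis with retention should give the (E)-iodoalkene.

Step 13
Reactants: 19 (E)-3-iodo-2-methylprop-2-en-1-ol
Product: 20 (E)-3-iodo-2-methylprop-2-enal
Conditions: MnO2 (excess), CH2Cl2, rt; filtered, used as solution
Reagents that add atoms: none
Why: MnO2 oxidises the allylic alcohol chemoselectively to the enal (allylic oxidation) without affecting the vinyl iodide or its geometry.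

Step 14
Reactants: 20 (E)-3-iodo-2-methylprop-2-enal; 21 diethyl [(E)-3-phenylprop-2-en-1-yl]phosphonate
Product: 22 [(1E,3E,5E)-6-iodo-5-methylhexa-1,3,5-trien-1-yl]benzene
Conditions: 21, NaN(SiMe3)2, THF, −78 °C; then 20, −78 → 0 °C, dark
Reagents that add atoms: none
Why: Horner–Wadsworth–Emmons olefination with the allylic (cinnamyl) phosphonate anion should form the new disubstituted alkene with E geometry and extend the iodoenal to the (E,E,E)-triene.

Step 15
Reactants: 22 [(1E,3E,5E)-6-iodo-5-methylhexa-1,3,5-trien-1-yl]benzene; 16 ethyl (2E,4Z,6R,7E)-4-ethyl-8-iodo-2,6-dimethylnona-2,4,7-trienoate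
Product: 25 ethyl (2E,4Z,6S,7E,9E,11E,13E)-4-ethyl-2,6,8,10-tetramethyl-14-phenyltetradeca-2,4,7,9,11,13-hexaenoate, via trienyllithium 23 (not isolated), via trienylzinc chloride 24 (not isolated)
Conditions: 22, t-BuLi (2.0 equiv), Et2O, −78 °C; ZnCl2, THF, −78 → 0 °C; then 16, Pd(PPh3)4 (5 mol%), THF, rt, dark
Reagents that add atoms: none
Why: Negishi cross-coupling: iodine–lithium exchange and transmetalation to zinc proceed with retention, and the Pd-catalysed coupling of two alkenyl partners is stereospecific and tolerates the ester, so all alkene geometries and the stereocentre should be carried into the hexaene.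

Step 16
Reactants: 25 ethyl (2E,4Z,6S,7E,9E,11E,13E)-4-ethyl-2,6,8,10-tetramethyl-14-phenyltetradeca-2,4,7,9,11,13-hexaenoate
Product: 26 (2E,4Z,6S,7E,9E,11E,13E)-4-ethyl-2,6,8,10-tetramethyl-14-phenyltetradeca-2,4,7,9,11,13-hexaen-1-ol
Conditions: i-Bu2AlH (2.5 equiv), CH2Cl2, −78 °C, dark; aq. KNaC4H4O6
Reagents that add atoms: none
Why: 1,2-Reduction of the dienoate with i-Bu2AlH at low temperature should give the primary allylic alcohol without touching the polyene or the bis-allylic stereocentre.

Step 17
Reactants: 26 (2E,4Z,6S,7E,9E,11E,13E)-4-ethyl-2,6,8,10-tetramethyl-14-phenyltetradeca-2,4,7,9,11,13-hexaen-1-ol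
Product: 27 (2E,4Z,6S,7E,9E,11E,13E)-4-ethyl-2,6,8,10-tetramethyl-14-phenyltetradeca-2,4,7,9,11,13-hexaenal
Conditions: MnO2 (excess), CH2Cl2, 0 °C, dark; filtered cold, used at once
Reagents that add atoms: none
Why: Allylic oxidation with MnO2 is neutral and selective for the dienylic alcohol, so the hexaenal should form without isomerisation and is kept cold and dilute for the next step.

Step 18
Reactants: 27 (2E,4Z,6S,7E,9E,11E,13E)-4-ethyl-2,6,8,10-tetramethyl-14-phenyltetradeca-2,4,7,9,11,13-hexaenal
Product: 28 (1R,3aR,4R,5S,7aS)-3-ethyl-1,4,5,7-tetramethyl-5-[(1E,3E)-4-phenylbuta-1,3-dien-1-yl]-3a,4,5,7a-tetrahydro-1H-indene-4-carbaldehyde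
Conditions: Me2AlCl (1.2 equiv), CH2Cl2 (0.005 M), −78 → −20 °C, dark; aq. NaHCO3
Reagents that add atoms: none
Why: Concerted, asynchronous [4+2] cycloaddition (intramolecular Diels–Alder reaction, normal electron demand) in which the Me2AlCl-bound (E)-2-methylenal C2=C3 adds to the s-cis C7=C8–C9=C10 diene and forms C3–C7 and C2–C10 at once; the closest known reaction type is the Lewis-acid-promoted cyclisation of terminally activated 1,3,8-nonatrienals to trans-fused hydrindenes, which is also the presumed biosynthetic ring construction of this polyketide family. The cyclohexene closes as the six-membered cycloadduct ring (suprafacial on both components), and the cyclopentene closes at the same time by the C3–C7 bond across the three-atom tether C4=C5–C6, whose (4Z) double bond already holds C3 and C6 cis so that only a five-membered bridging ring can form. The relative configuration of C2 and C3 (indene C4 and C3a) follows from the E geometry of the dienophile, that of C7 and C10 (indene C7a and C5) from the (7E,9E) geometry of the diene with H-7 and the 10-methyl group inside, and the endo position of the aluminium-bound formyl group links the two pairs and gives the trans ring fusion with formyl and dienyl chain cis. The diene face is set by the C6 stereocentre: allylic 1,3-strain with the 8-methyl group keeps H-6 eclipsed with C7=C8, so the tether reaches the dienophile from the face that leaves the 6-methyl group cis to H-7 in the product. The step needs endo selectivity, π-facial selectivity and periselectivity: the small Lewis acid on the carbonyl oxygen (larger LUMO coefficient, secondary overlap) and the low temperature should secure endo, the allylic strain secures the face, and only the C7–C10 diene can reach C2=C3 through a short tether, its s-cis form being favoured because the 8- and 10-methyl groups clash in the s-trans form.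

Step 19
Reactants: 28 (1R,3aR,4R,5S,7aS)-3-ethyl-1,4,5,7-tetramethyl-5-[(1E,3E)-4-phenylbuta-1,3-dien-1-yl]-3a,4,5,7a-tetrahydro-1H-indene-4-carbaldehyde
Product: 29 (1R,3aR,4R,5S,7aS)-3-ethyl-1,4,5,7-tetramethyl-5-[(1E,3E)-4-phenylbuta-1,3-dien-1-yl]-3a,4,5,7a-tetrahydro-1H-indene-4-carboxylic acid (22-nor-zyggomphic acid B)
Conditions: NaClO2, NaH2PO4, 2-methyl-2-butene, t-BuOH/H2O, 0 °C → rt
Reagents that add atoms: sodium chlorite [Na+].[O-]Cl=O
Why: Pinnick oxidation (chlorous acid with 2-methyl-2-butene as hypochlorite scavenger) should convert the hindered aldehyde on the quaternary carbon into the acid, which has no epimerisable position, without attack on the alkenes.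

## Compound list

1 | methyl (R)-3-hydroxy-2-methylpropanoate ((R)-Roche ester) | OC[C@@H](C)C(=O)OC | starting material
2 | methyl (R)-3-[(tert-butyldimethylsilyl)oxy]-2-methylpropanoate | CC(C)(C)[Si](C)(C)OC[C@@H](C)C(=O)OC | intermediate
3 | (R)-3-[(tert-butyldimethylsilyl)oxy]-2-methylpropanal | CC(C)(C)[Si](C)(C)OC[C@@H](C)C=O | intermediate
4 | (S)-tert-butyldimethyl[(2-methylbut-3-yn-1-yl)oxy]silane | CC(C)(C)[Si](C)(C)OC[C@@H](C)C#C | intermediate
5 | (S)-tert-butyldimethyl[(2-methylpent-3-yn-1-yl)oxy]silane | CC(C)(C)[Si](C)(C)OC[C@@H](C)C#CC | intermediate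
6 | chloro{(2E,4S)-5-[(tert-butyldimethylsilyl)oxy]-4-methylpent-2-en-2-yl}zirconocene (formed in situ) | CC(C)(C)[Si](C)(C)OC[C@@H](C)/C=C(\C)[Zr](Cl)(C1C=CC=C1)C1C=CC=C1 | intermediate
7 | (S,E)-tert-butyl[(4-iodo-2-methylpent-3-en-1-yl)oxy]dimethylsilane | CC(C)(C)[Si](C)(C)OC[C@@H](C)/C=C(\C)I | intermediate
8 | (S,E)-4-iodo-2-methylpent-3-en-1-ol | OC[C@@H](C)/C=C(\C)I | intermediate
9 | (S,E)-4-iodo-2-methylpent-3-enal | O=C[C@@H](C)/C=C(\C)I | intermediate
10 | methyl 2-[bis(2,2,2-trifluoroethoxy)phosphoryl]acetate | COC(=O)CP(=O)(OCC(F)(F)F)OCC(F)(F)F | starting material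
11 | methyl 2-[bis(2,2,2-trifluoroethoxy)phosphoryl]butanoate (racemic) | CCC(C(=O)OC)P(=O)(OCC(F)(F)F)OCC(F)(F)F | intermediate
12 | methyl (2Z,4R,5E)-2-ethyl-6-iodo-4-methylhepta-2,5-dienoate | COC(=O)/C(CC)=C\[C@@H](C)/C=C(\C)I | intermediate
13 | (2Z,4R,5E)-2-ethyl-6-iodo-4-methylhepta-2,5-dien-1-ol | OC/C(CC)=C\[C@@H](C)/C=C(\C)I | intermediate
14 | ethyl 2-(triphenylphosphoranylidene)propanoate | CCOC(=O)C(C)=P(c1ccccc1)(c1ccccc1)c1ccccc1 | starting material
15 | (2Z,4R,5E)-2-ethyl-6-iodo-4-methylhepta-2,5-dienal (formed in situ) | O=C/C(CC)=C\[C@@H](C)/C=C(\C)I | intermediate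
16 | ethyl (2E,4Z,6R,7E)-4-ethyl-8-iodo-2,6-dimethylnona-2,4,7-trienoate | CCOC(=O)/C(C)=C/C(CC)=C\[C@@H](C)/C=C(\C)I | intermediate
17 | prop-2-yn-1-ol | OCC#C | starting material
18 | dimethyl{[(E)-3-(dimethylalumanyl)-2-methylprop-2-en-1-yl]oxy}alumane (formed in situ) | C[Al](C)OC/C(C)=C/[Al](C)C | intermediate
19 | (E)-3-iodo-2-methylprop-2-en-1-ol | OC/C(C)=C/I | intermediate
20 | (E)-3-iodo-2-methylprop-2-enal | O=C/C(C)=C/I | intermediate
21 | diethyl [(E)-3-phenylprop-2-en-1-yl]phosphonate (diethyl cinnamylphosphonate) | CCOP(=O)(C/C=C/c1ccccc1)OCC | starting material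
22 | [(1E,3E,5E)-6-iodo-5-methylhexa-1,3,5-trien-1-yl]benzene | I/C=C(\C)/C=C/C=C/c1ccccc1 | intermediate
23 | [(1E,3E,5E)-2-methyl-6-phenylhexa-1,3,5-trien-1-yl]lithium (formed in situ) | [Li]/C=C(\C)/C=C/C=C/c1ccccc1 | intermediate
24 | chloro[(1E,3E,5E)-2-methyl-6-phenylhexa-1,3,5-trien-1-yl]zinc (formed in situ) | Cl[Zn]/C=C(\C)/C=C/C=C/c1ccccc1 | intermediate
25 | ethyl (2E,4Z,6S,7E,9E,11E,13E)-4-ethyl-2,6,8,10-tetramethyl-14-phenyltetradeca-2,4,7,9,11,13-hexaenoate | CCOC(=O)/C(C)=C/C(CC)=C\[C@@H](C)/C=C(C)/C=C(C)/C=C/C=C/c1ccccc1 | intermediate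
26 | (2E,4Z,6S,7E,9E,11E,13E)-4-ethyl-2,6,8,10-tetramethyl-14-phenyltetradeca-2,4,7,9,11,13-hexaen-1-ol | OC/C(C)=C/C(CC)=C\[C@@H](C)/C=C(C)/C=C(C)/C=C/C=C/c1ccccc1 | intermediate
27 | (2E,4Z,6S,7E,9E,11E,13E)-4-ethyl-2,6,8,10-tetramethyl-14-phenyltetradeca-2,4,7,9,11,13-hexaenal | O=C/C(C)=C/C(CC)=C\[C@@H](C)/C=C(C)/C=C(C)/C=C/C=C/c1ccccc1 | intermediate
28 | (1R,3aR,4R,5S,7aS)-3-ethyl-1,4,5,7-tetramethyl-5-[(1E,3E)-4-phenylbuta-1,3-dien-1-yl]-3a,4,5,7a-tetrahydro-1H-indene-4-carbaldehyde (trans ring fusion) | CCC1=C[C@@H](C)[C@@H]2C(C)=C[C@](C)(/C=C/C=C/c3ccccc3)[C@](C)(C=O)[C@@H]12 | intermediate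
29 | (1R,3aR,4R,5S,7aS)-3-ethyl-1,4,5,7-tetramethyl-5-[(1E,3E)-4-phenylbuta-1,3-dien-1-yl]-3a,4,5,7a-tetrahydro-1H-indene-4-carboxylic acid (22-nor-zyggomphic acid B) | CCC1=C[C@@H](C)[C@@H]2C(C)=C[C@](C)(/C=C/C=C/c3ccccc3)[C@](C)(C(=O)O)[C@@H]12 | target

## Step count and risks

Total step count: 19. Longest linear sequence: 15 steps (steps 1–7, 9–11 and 15–19, from compound 1).

Steps most likely to fail:

**Step 18 (key cycloaddition).** What may go wrong: erosion of endo selectivity, because a tether-endo (cis-fused) transition state avoids the contact between the 2-methyl group and the inside 10-methyl group; and Lewis-acid-induced cationic oligomerisation of the tetraene. The fallback sets out from hexaenoate 25. Saponification (LiOH, THF/MeOH/H2O, rt, dark) should give (2E,4Z,6S,7E,9E,11E,13E)-4-ethyl-2,6,8,10-tetramethyl-14-phenyltetradeca-2,4,7,9,11,13-hexaenoic acid F1. This acid is then cyclised without any Lewis acid by warming in dilute, degassed water/acetonitrile (LiCl, 60 °C, dark), a thermal carboxyl-level intramolecular Diels–Alder reaction in which hydrophobic packing favours the compact endo transition state. It comes back to the route at target 29 and makes steps 16–19 unnecessary.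

**Step 9 (Z-olefination).** What may go wrong: insufficient Z-selectivity of the α-ethyl phosphonate with the α-branched aldehyde, and partial epimerisation of the α-stereocentre by the phosphonate anion. The fallback sets out from alkyne 5 and fixes the C4=C5 geometry by a halo-olefination and a stereospecific cross-coupling after the fragments are joined. Hydrozirconation of 5 (through 6), transmetalation with ZnCl2 and Pd(PPh3)4-catalysed coupling with iodotriene 22 should give tert-butyldimethyl{[(2S,3E,5E,7E,9E)-2,4,6-trimethyl-10-phenyldeca-3,5,7,9-tetraen-1-yl]oxy}silane F2. Bu4NF (THF, 0 °C) should then give (2S,3E,5E,7E,9E)-2,4,6-trimethyl-10-phenyldeca-3,5,7,9-tetraen-1-ol F3, and buffered Dess–Martin oxidation (2S,3E,5E,7E,9E)-2,4,6-trimethyl-10-phenyldeca-3,5,7,9-tetraenal F4. Stork–Zhao olefination with Ph3P=C(I)Et (from propyltriphenylphosphonium bromide, n-BuLi, I2, then NaN(SiMe3)2, THF, −78 °C) should give the (Z)-iodoalkene [(1E,3E,5E,7E,9S,10Z)-11-iodo-5,7,9-trimethyltrideca-1,3,5,7,10-pentaen-1-yl]benzene F5. Stille coupling (Pd2(dba)3, AsPh3, CuI, DMF, rt) with (E)-2-methyl-3-(tributylstannyl)prop-2-en-1-ol F6, made from iodoalcohol 19 with (Bu3Sn)2 and Pd(PPh3)4, comes back to the route at hexaenol 26. This fallback fixes the selectivity problem only, since aldehyde F4 is still epimerisable.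

**Step 15 (fragment union).** What may go wrong: competing addition of t-BuLi to the styryl triene during iodine–lithium exchange, geometric scrambling of the trienyl metal, and homocoupling. The fallback sets out from iodotriene 22. Miyaura borylation (B2pin2, PdCl2(PPh3)2, PPh3, KOPh, toluene, 50 °C) should give 4,4,5,5-tetramethyl-2-[(1E,3E,5E)-2-methyl-6-phenylhexa-1,3,5-trien-1-yl]-1,3,2-dioxaborolane F7 without any organolithium. Suzuki–Miyaura coupling of this boronate with iodide 16 (Pd(PPh3)4, aq. K3PO4, THF, rt) comes back to the route at hexaenoate 25.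

## Further compounds

F1 | step 18 | (2E,4Z,6S,7E,9E,11E,13E)-4-ethyl-2,6,8,10-tetramethyl-14-phenyltetradeca-2,4,7,9,11,13-hexaenoic acid | OC(=O)/C(C)=C/C(CC)=C\[C@@H](C)/C=C(C)/C=C(C)/C=C/C=C/c1ccccc1
F2 | step 9 | tert-butyldimethyl{[(2S,3E,5E,7E,9E)-2,4,6-trimethyl-10-phenyldeca-3,5,7,9-tetraen-1-yl]oxy}silane | CC(C)(C)[Si](C)(C)OC[C@@H](C)/C=C(C)/C=C(C)/C=C/C=C/c1ccccc1
F3 | step 9 | (2S,3E,5E,7E,9E)-2,4,6-trimethyl-10-phenyldeca-3,5,7,9-tetraen-1-ol | OC[C@@H](C)/C=C(C)/C=C(C)/C=C/C=C/c1ccccc1
F4 | step 9 | (2S,3E,5E,7E,9E)-2,4,6-trimethyl-10-phenyldeca-3,5,7,9-tetraenal | O=C[C@@H](C)/C=C(C)/C=C(C)/C=C/C=C/c1ccccc1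
F5 | step 9 | [(1E,3E,5E,7E,9S,10Z)-11-iodo-5,7,9-trimethyltrideca-1,3,5,7,10-pentaen-1-yl]benzene | CC/C(I)=C/[C@@H](C)/C=C(C)/C=C(C)/C=C/C=C/c1ccccc1
F6 | step 9 | (E)-2-methyl-3-(tributylstannyl)prop-2-en-1-ol | OC/C(C)=C/[Sn](CCCC)(CCCC)CCCC
F7 | step 15 | 4,4,5,5-tetramethyl-2-[(1E,3E,5E)-2-methyl-6-phenylhexa-1,3,5-trien-1-yl]-1,3,2-dioxaborolane | CC1(C)OB(/C=C(\C)/C=C/C=C/c2ccccc2)OC1(C)C
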